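Assumption: the recombinant toluene‑dioxygenase strain E. coli JM109(pDTG601A) is treated as a laboratory biocatalyst (a reagent); ring positions are numbered as in the target (C1 carries CH2OBz, C2 is the vinyl CH, C3–C6 carry the oxygens, all four cis).

## Retrosynthetic overview

- No ring is built: the carbocycle is the benzene ring of ethyl benzoate 1, dearomatised once and kept.
- C5–O and C6–O go back to an enzymatic arene cis‑dihydroxylation of 1, giving diol ester 2.
- The CH2OBz arm goes back to the ester of 2: reduction to triol 3, then primary benzoylation to diene diol 4.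
- Key disconnection: the syn C3–O and C4–O bonds and the C5–O benzoyl ester are made from 4 in one flask, through osmium glycolates 5 and 6, to give the all‑cis target 7.

## Route

Step 1
Reactants: 1 ethyl benzoate
Product: 2 ethyl (5S,6R)-5,6-dihydroxycyclohexa-1,3-diene-1-carboxylate
Conditions: E. coli JM109(pDTG601A) whole cells (toluene dioxygenase), IPTG, glucose, air, pH 6.8 mineral medium, 35 °C; EtOAc extraction
Reagents that add atoms: dioxygen O=O
Why: Enzymatic arene cis‑dihydroxylation (toluene dioxygenase, a Rieske non‑heme iron enzyme) is established for ethyl benzoate; both atoms of O2 add to one enantiotopic face of the C2–C3 bond, setting the cis‑(5S,6R) diol that becomes C5 and C6 of the target.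

Step 2
Reactants: 2 ethyl (5S,6R)-5,6-dihydroxycyclohexa-1,3-diene-1-carboxylate
Product: 3 (1S,2R)-3-(hydroxymethyl)cyclohexa-3,5-diene-1,2-diol
Conditions: i-Bu2AlH (5 equiv), THF, −78 → −20 °C; MeOH, then Na2SO4·10H2O, filter (no acid)
Reagents that add atoms: none
Why: Hydride 1,2‑reduction of a conjugated ester to the allylic alcohol (DIBAL‑H reduction) leaves the diene and both stereocentres untouched, and the acid‑free work‑up avoids dehydration of the dihydrodiol to phenols.

Step 3
Reactants: 3 (1S,2R)-3-(hydroxymethyl)cyclohexa-3,5-diene-1,2-diol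
Product: 4 [(5S,6R)-5,6-dihydroxycyclohexa-1,3-dien-1-yl]methyl benzoate
Conditions: BzCl (1.05 equiv), 2,4,6-collidine, THF/CH2Cl2 (1:1), −78 → −40 °C
Reagents that add atoms: benzoyl chloride O=C(Cl)c1ccccc1
Why: Chemoselective esterification: with an acyl chloride and a hindered pyridine base at low temperature the unhindered primary allylic hydroxyl is acylated much faster than the two secondary ring hydroxyls, and no stereocentre is touched.

Step 4
Reactants: 4 [(5S,6R)-5,6-dihydroxycyclohexa-1,3-dien-1-yl]methyl benzoate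
Product: 7 [(3S,4S,5R,6R)-5-(benzoyloxy)-3,4,6-trihydroxycyclohex-1-en-1-yl]methyl benzoate, via osmium glycolate 5 (not isolated), via benzoylated osmium glycolate 6 (not isolated)
Conditions: OsO4 (1.0 equiv), TMEDA (1.05 equiv), CH2Cl2, −78 °C; then pyridine, BzCl (1.1 equiv), −78 → −20 °C; then MeOH, 2 M HCl, 0 °C → rt
Reagents that add atoms: osmium tetroxide O=[Os](=O)(=O)=O; benzoyl chloride O=C(Cl)c1ccccc1
Why: Proposed new method: a one‑flask hydroxyl‑directed syn‑dihydroxylation in which the osmate ester is kept on as a temporary diol mask for a site‑selective benzoylation; OsO4·TMEDA is a hydrogen‑bond acceptor, so the allylic 5‑OH (helped by the cis 6‑OH) steers octavalent osmium to the hydroxyl‑bearing face of the less hindered C3=C4 bond (C1=C2 is trisubstituted and deactivated by CH2OBz), and the [3+2] cycloaddition sets C3 and C4 all‑cis; the chelated hexavalent‑osmium glycolate 5 is substitution‑inert and hides O3 and O4, so BzCl/pyridine chooses only between the equatorial, non‑allylic 5‑OH and the pseudoaxial, allylic 6‑OH, which is crowded by C1–CH2OBz and lies 1,3‑syn to the osmate oxygen on C4, giving 5‑benzoate 6, and acidic methanol then frees the diol without base‑induced acyl migration; the closest known reaction types are the directed dihydroxylation of allylic alcohols with OsO4/TMEDA (isolable osmate esters) and the regioselective acylation of diols masked as stannylene or boronate esters.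

## Compound list

1 | ethyl benzoate | CCOC(=O)c1ccccc1 | starting material
2 | ethyl (5S,6R)-5,6-dihydroxycyclohexa-1,3-diene-1-carboxylate | CCOC(=O)C1=CC=C[C@H](O)[C@@H]1O | intermediate
3 | (1S,2R)-3-(hydroxymethyl)cyclohexa-3,5-diene-1,2-diol | OCC1=CC=C[C@H](O)[C@@H]1O | intermediate
4 | [(5S,6R)-5,6-dihydroxycyclohexa-1,3-dien-1-yl]methyl benzoate | O=C(OCC1=CC=C[C@H](O)[C@@H]1O)c1ccccc1 | intermediate
5 | OsO2(TMEDA) 3,4-glycolate of [(3S,4S,5R,6R)-3,4,5,6-tetrahydroxycyclohex-1-en-1-yl]methyl benzoate (hexavalent osmium bound to O3 and O4; 5-OH and 6-OH free; all four oxygens cis) | O=C(OCC1=C[C@H](O2)[C@H](O[Os-2]23(=O)(=O)[N+](C)(C)CC[N+]3(C)C)[C@H](O)[C@@H]1O)c1ccccc1 | intermediate (not isolated)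
6 | 5-O-benzoyl derivative of 5 (6-OH free) | O=C(OCC1=C[C@H](O2)[C@H](O[Os-2]23(=O)(=O)[N+](C)(C)CC[N+]3(C)C)[C@H](OC(=O)c4ccccc4)[C@@H]1O)c1ccccc1 | intermediate (not isolated)
7 | [(3S,4S,5R,6R)-5-(benzoyloxy)-3,4,6-trihydroxycyclohex-1-en-1-yl]methyl benzoate | O=C(OCC1=C[C@H](O)[C@H](O)[C@H](OC(=O)c2ccccc2)[C@@H]1O)c1ccccc1 | target

## Count and risks

Total step count: 4. Longest linear sequence: 4.

Steps most likely to fail:

1. Step 4 (the proposed new step). The risks are osmylation of the C1=C2 bond directed by the 6‑OH, benzoylation at O6 instead of O5, and acyl migration during osmate cleavage. The fallback uses known chemistry, sets out from 4 and comes back at 7. It separates the two events and lets a catalyst choose the benzoate site. Directed dihydroxylation of 4 with OsO4/TMEDA in CH2Cl2 at −78 °C (through 5) and cleavage with HCl/MeOH give the free all‑cis tetrol [(3S,4S,5R,6R)-3,4,5,6-tetrahydroxycyclohex-1-en-1-yl]methyl benzoate F1. Borinic‑acid‑catalysed monoacylation (2‑aminoethyl diphenylborinate 10 mol %, BzCl, i‑Pr2NEt, MeCN, rt) then benzoylates the equatorial hydroxyl of a cis‑diol pair; 5‑OH is the equatorial hydroxyl flanked by two axial ones. Any 3‑O‑benzoate is removed by chromatography to give 7.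

2. Step 2. Triol 3 is water‑soluble, sticks to aluminium salts and aromatises with traces of acid. The fallback sets out from 2 and comes back at 4, bypassing 3 and step 3 by working on lipophilic silyl ethers. TESCl/imidazole in DMF at 0 °C gives ethyl (5S,6R)-5,6-bis(triethylsilyloxy)cyclohexa-1,3-diene-1-carboxylate F2. i‑Bu2AlH in CH2Cl2 at −78 °C gives [(5S,6R)-5,6-bis(triethylsilyloxy)cyclohexa-1,3-dien-1-yl]methanol F3. BzCl/pyridine/DMAP at 0 °C gives [(5S,6R)-5,6-bis(triethylsilyloxy)cyclohexa-1,3-dien-1-yl]methyl benzoate F4. Bu4NF buffered with AcOH in THF at 0 °C removes both silyl groups to give 4.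

3. Step 3. The risks are over‑benzoylation, secondary benzoates and benzoyl migration on the sensitive triol. The fallback sets out from 3 and comes back at 4, and replaces kinetic selectivity by temporary protection of the cis‑diol. PhB(OH)2 with MgSO4 in CH2Cl2 gives the cyclic phenylboronate of the 1,2-diol of 3 (CH2OH free, stereocentres as in 3) F5. BzCl/pyridine at 0 °C gives the benzoate of that cyclic phenylboronate F6. Transesterification with pinacol in CH2Cl2 at rt releases 4.

## Further compounds

F1 | step 4 | [(3S,4S,5R,6R)-3,4,5,6-tetrahydroxycyclohex-1-en-1-yl]methyl benzoate | O=C(OCC1=C[C@H](O)[C@H](O)[C@H](O)[C@@H]1O)c1ccccc1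
F2 | step 2 | ethyl (5S,6R)-5,6-bis(triethylsilyloxy)cyclohexa-1,3-diene-1-carboxylate | CCOC(=O)C1=CC=C[C@H](O[Si](CC)(CC)CC)[C@@H]1O[Si](CC)(CC)CC
F3 | step 2 | [(5S,6R)-5,6-bis(triethylsilyloxy)cyclohexa-1,3-dien-1-yl]methanol | OCC1=CC=C[C@H](O[Si](CC)(CC)CC)[C@@H]1O[Si](CC)(CC)CC
F4 | step 2 | [(5S,6R)-5,6-bis(triethylsilyloxy)cyclohexa-1,3-dien-1-yl]methyl benzoate | O=C(OCC1=CC=C[C@H](O[Si](CC)(CC)CC)[C@@H]1O[Si](CC)(CC)CC)c1ccccc1
F5 | step 3 | cyclic phenylboronate of the 1,2-diol of 3 (CH2OH free, stereocentres as in 3) | OCC1=CC=C[C@H](OB2c3ccccc3)[C@@H]1O2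
F6 | step 3 | benzoate of the cyclic phenylboronate F5 | O=C(OCC1=CC=C[C@H](OB2c3ccccc3)[C@@H]1O2)c1ccccc1
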